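**Retrosynthetic overview**

1. Locants used in the text (not those of the systematic names): ring A is the benzoate ring (C1 CO2Me, C2 CH3, C4 OH, C5 CH2OH, C6 ether O); ring B is the benzene ring of the phthalide (C3a', C4' CH3, C5' ether O, C6' OH, C7' OH, C7a'); ring C is the lactone (C1', O2', C3').
2. Feature on which the strategy rests: C3' (on C3a') and the C4' methyl are neighbouring benzylic carbons of ring B, and only C3' is ortho to the C1' carboxyl on C7a'. Ring C is therefore cut at O2'–C3' back to a 5,6-dimethylbenzoic acid, in which the carboxyl group decides which methyl is oxidised.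
3. The diaryl ether C6–O–C5' is cut to a ring B phenol and a ring A fluoride flanked by a C5 formyl group and the C1 ester (SNAr). C5 stays an aldehyde through the lactonisation and is reduced last, because a C5 acetoxymethyl group next to the C4 phenoxide could be lost as an o-quinone methide during basic deacetylation.
4. Ring A comes from 3-fluoro-5-methylphenol (para bromination, lithiation/formylation between F and O, methoxycarbonylation). Ring B comes from 4,5-dimethylcatechol (isopropylidene ketal, dibromination, single bromine–lithium exchange/Boc2O, hydroxylation).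
5. Order of ring formation: rings A and B are bought as benzenes, the dioxole is a temporary ring, and ring C is the only ring of the target that is built (step 12).

Key step: step 12

Remark: 4,5-dimethylbenzene-1,2-diol (4,5-dimethylcatechol) is taken as a purchasable building block.

**Route**

Step 1
Reactants: 1 3-fluoro-5-methylphenol
Product: 2 1-fluoro-3-(methoxymethoxy)-5-methylbenzene
Conditions: MOMCl, i-Pr2NEt, CH2Cl2, 0 °C → rt
Reagents that add atoms: chloromethyl methyl ether, COCCl
Why: O-alkylation of the phenol with the reactive α-chloro ether (Williamson-type etherification) should give the MOM ether, which later directs the lithiation and is removed by acid.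

Step 2
Reactants: 2 1-fluoro-3-(methoxymethoxy)-5-methylbenzene
Product: 3 2-bromo-1-fluoro-5-(methoxymethoxy)-3-methylbenzene
Conditions: NBS, MeCN, 0 °C → rt
Reagents that add atoms: N-bromosuccinimide, O=C1CCC(=O)N1Br
Why: Electrophilic aromatic bromination with NBS in acetonitrile should go mainly para to the strongest donor, the acetal oxygen, at the carbon between F and CH3, as in the para-selective bromination of 3-substituted anisoles.

Step 3
Reactants: 3 2-bromo-1-fluoro-5-(methoxymethoxy)-3-methylbenzene
Product: 5 3-bromo-2-fluoro-6-(methoxymethoxy)-4-methylbenzaldehyde, via aryllithium 4 (not isolated)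
Conditions: LiN(i-Pr)2, THF, −78 °C; then DMF, −78 °C; AcOH quench
Reagents that add atoms: N,N-dimethylformamide, CN(C)C=O
Why: Directed ortho-metalation, in which the amide base removes the most acidic proton (flanked by F and OMOM) at −78 °C without touching the C–Br bond, followed by formylation of the aryllithium with DMF.

Step 4
Reactants: 5 3-bromo-2-fluoro-6-(methoxymethoxy)-4-methylbenzaldehyde
Product: 6 methyl 2-fluoro-3-formyl-4-(methoxymethoxy)-6-methylbenzoate
Conditions: Pd(OAc)2 (5 mol %), Xantphos (10 mol %), CO (1 atm), MeOH (10 equiv), Et3N, toluene, 80 °C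
Reagents that add atoms: carbon monoxide, [C-]#[O+]; methanol, CO
Why: Palladium-catalysed methoxycarbonylation of the aryl bromide (oxidative addition, CO insertion, methanolysis of the acylpalladium) should proceed at atmospheric pressure with the wide-bite-angle ligand, the aldehyde and the MOM ether being inert.

Step 5
Reactants: 7 4,5-dimethylbenzene-1,2-diol
Product: 8 2,2,5,6-tetramethyl-1,3-benzodioxole
Conditions: 2,2-dimethoxypropane, TsOH·H2O (cat.), toluene, reflux, MeOH removed over 4 Å sieves
Reagents that add atoms: 2,2-dimethoxypropane, COC(C)(C)OC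
Why: Acid-catalysed transketalisation of the catechol, driven by removal of methanol, should give the base-stable isopropylidene ketal.

Step 6
Reactants: 8 2,2,5,6-tetramethyl-1,3-benzodioxole
Product: 9 4,7-dibromo-2,2,5,6-tetramethyl-1,3-benzodioxole
Conditions: NBS (2.1 equiv), MeCN, 0 °C → rt, dark
Reagents that add atoms: N-bromosuccinimide, O=C1CCC(=O)N1Br
Why: Twofold electrophilic aromatic bromination at the only two free ring positions of the electron-rich arene, each ortho to a dioxole oxygen, so that the symmetry of 8 leaves no regiochemical question.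

Step 7
Reactants: 9 4,7-dibromo-2,2,5,6-tetramethyl-1,3-benzodioxole
Product: 11 tert-butyl 7-bromo-2,2,5,6-tetramethyl-1,3-benzodioxole-4-carboxylate, via monolithio compound 10 (not isolated)
Conditions: n-BuLi (1.0 equiv), THF, −78 °C; then cannulation into Boc2O, THF, −78 °C → rt; AcOH quench
Reagents that add atoms: di-tert-butyl dicarbonate, CC(C)(C)OC(=O)OC(=O)OC(C)(C)C
Why: Bromine–lithium exchange on the symmetric dibromide should stop after one exchange, and acylation of the aryllithium with Boc2O under inverse addition gives the tert-butyl ester, which its two ortho substituents shield from a second addition.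

Step 8
Reactants: 11 tert-butyl 7-bromo-2,2,5,6-tetramethyl-1,3-benzodioxole-4-carboxylate
Product: 12 tert-butyl 7-hydroxy-2,2,5,6-tetramethyl-1,3-benzodioxole-4-carboxylate
Conditions: Pd2(dba)3 (2 mol %), t-BuXPhos (8 mol %), KOH, 1,4-dioxane/H2O, 100 °C; then aq. HCl
Reagents that add atoms: potassium hydroxide, [K+].[OH-]
Why: Palladium-catalysed hydroxylation of the aryl bromide (C–O cross-coupling with hydroxide under a bulky biarylphosphine) should give the phenol, the hindered tert-butyl ester and the ketal being stable to aqueous KOH.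

Step 9
Reactants: 6 methyl 2-fluoro-3-formyl-4-(methoxymethoxy)-6-methylbenzoate; 12 tert-butyl 7-hydroxy-2,2,5,6-tetramethyl-1,3-benzodioxole-4-carboxylate
Product: 13 tert-butyl 7-[2-formyl-6-(methoxycarbonyl)-3-(methoxymethoxy)-5-methylphenoxy]-2,2,5,6-tetramethyl-1,3-benzodioxole-4-carboxylate
Conditions: Cs2CO3, DMSO, 80 °C
Reagents that add atoms: none
Why: Nucleophilic aromatic substitution by addition–elimination, in which the fluoride of 6 is activated by the ortho formyl and ortho ester groups and the caesium phenoxide of 12 displaces it to form the crowded diaryl ether.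

Step 10
Reactants: 13 tert-butyl 7-[2-formyl-6-(methoxycarbonyl)-3-(methoxymethoxy)-5-methylphenoxy]-2,2,5,6-tetramethyl-1,3-benzodioxole-4-carboxylate
Product: 14 4-[2-formyl-3-hydroxy-6-(methoxycarbonyl)-5-methylphenoxy]-2,3-dihydroxy-5,6-dimethylbenzoic acid
Conditions: TFA/H2O (9:1), rt → 40 °C
Reagents that add atoms: none
Why: Acidolysis should remove the three acid-labile groups in one operation (hydrolysis of the MOM acetal and of the catechol ketal, loss of isobutene from the tert-butyl ester), while the methyl ester, the aldehyde and the diaryl ether are stable to aqueous TFA.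

Step 11
Reactants: 14 4-[2-formyl-3-hydroxy-6-(methoxycarbonyl)-5-methylphenoxy]-2,3-dihydroxy-5,6-dimethylbenzoic acid
Product: 16 2,3-diacetoxy-4-[3-acetoxy-2-formyl-6-(methoxycarbonyl)-5-methylphenoxy]-5,6-dimethylbenzoic acid, via mixed acetic anhydride 15 (not isolated)
Conditions: Ac2O, pyridine, DMAP (cat.), 0 °C → rt; then H2O/THF, rt
Reagents that add atoms: acetic anhydride, CC(=O)OC(C)=O
Why: DMAP-catalysed acetylation of the three phenols also converts the carboxyl group into the mixed anhydride, which water then cleaves at its unhindered acetyl carbonyl while the aryl acetates survive, as in the preparation of acetylsalicylic acid.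

Step 12
Reactants: 16 2,3-diacetoxy-4-[3-acetoxy-2-formyl-6-(methoxycarbonyl)-5-methylphenoxy]-5,6-dimethylbenzoic acid
Product: 17 methyl 4-acetoxy-2-[(6,7-diacetoxy-4-methyl-1-oxo-1,3-dihydroisobenzofuran-5-yl)oxy]-3-formyl-6-methylbenzoate
Conditions: graphite anode, Pt cathode, undivided cell, n-Bu4NBF4, 2,6-lutidine (0.5 equiv), CH2Cl2/HFIP (4:1), constant current, ca. 3 F/mol, rt
Reagents that add atoms: none
Why: One-electron oxidation of the carboxylate of 16 at the anode gives the aroyloxy radical, which takes a hydrogen atom from the methyl group ortho to the carboxyl (the future C3') through a six-membered transition state, and a second anodic electron transfer turns the benzylic radical into the benzylic cation, which the carboxyl oxygen captures to form the O2'–C3' bond. The closest known reaction type is the electrochemical dehydrogenative C(sp3)–H lactonisation of 2-alkylbenzoic acids to phthalides. Ring C (C1', O2', C3', C3a', C7a') closes as a five-membered lactone by attack of the carboxyl oxygen on the exocyclic benzylic carbon, a cation–carboxylate collapse in which the other four ring atoms are already held in one plane by ring B. No stereocentre is formed. The step needs site selectivity among three aryl methyl groups and chemoselectivity for the carboxylate over both arenes: only the methyl ortho to the carboxyl is within reach of the oxygen radical and can close a lactone, and the three aryl acetates, the methyl ester and the formyl group keep the oxidation potential of both rings above that of the carboxylate. The phthalide formed no longer carries a carboxylate and should therefore resist further oxidation at C3'.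

Step 13
Reactants: 17 methyl 4-acetoxy-2-[(6,7-diacetoxy-4-methyl-1-oxo-1,3-dihydroisobenzofuran-5-yl)oxy]-3-formyl-6-methylbenzoate
Product: 19 methyl 2-[(6,7-dihydroxy-4-methyl-1-oxo-1,3-dihydroisobenzofuran-5-yl)oxy]-4-hydroxy-3-(hydroxymethyl)-6-methylbenzoate, via trihydroxy aldehyde 18 (not isolated)
Conditions: K2CO3, degassed MeOH, argon, 0 °C → rt; then NaBH4, 0 °C; 1 M HCl to pH 4
Reagents that add atoms: none
Why: Base-mediated transesterification removes the three aryl acetates first, so that C5 never carries a leaving group beside the C4 phenoxide, and NaBH4 then reduces the aryl aldehyde chemoselectively beside the phthalide and the methyl ester, the mild acidification reclosing any opened lactone.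

**Compound list**

1 | 3-fluoro-5-methylphenol | Cc1cc(O)cc(F)c1 | starting material
2 | 1-fluoro-3-(methoxymethoxy)-5-methylbenzene | COCOc1cc(C)cc(F)c1 | intermediate
3 | 2-bromo-1-fluoro-5-(methoxymethoxy)-3-methylbenzene | COCOc1cc(C)c(Br)c(F)c1 | intermediate
4 | [3-bromo-2-fluoro-6-(methoxymethoxy)-4-methylphenyl]lithium | [Li]c1c(F)c(Br)c(C)cc1OCOC | intermediate
5 | 3-bromo-2-fluoro-6-(methoxymethoxy)-4-methylbenzaldehyde | COCOc1cc(C)c(Br)c(F)c1C=O | intermediate
6 | methyl 2-fluoro-3-formyl-4-(methoxymethoxy)-6-methylbenzoate | COCOc1cc(C)c(C(=O)OC)c(F)c1C=O | intermediate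
7 | 4,5-dimethylbenzene-1,2-diol (4,5-dimethylcatechol) | Cc1cc(O)c(O)cc1C | starting material
8 | 2,2,5,6-tetramethyl-1,3-benzodioxole | Cc1cc2OC(C)(C)Oc2cc1C | intermediate
9 | 4,7-dibromo-2,2,5,6-tetramethyl-1,3-benzodioxole | Cc1c(Br)c2OC(C)(C)Oc2c(Br)c1C | intermediate
10 | (7-bromo-2,2,5,6-tetramethyl-1,3-benzodioxol-4-yl)lithium | [Li]c1c(C)c(C)c(Br)c2OC(C)(C)Oc12 | intermediate
11 | tert-butyl 7-bromo-2,2,5,6-tetramethyl-1,3-benzodioxole-4-carboxylate | Cc1c(Br)c2OC(C)(C)Oc2c(C(=O)OC(C)(C)C)c1C | intermediate
12 | tert-butyl 7-hydroxy-2,2,5,6-tetramethyl-1,3-benzodioxole-4-carboxylate | Cc1c(O)c2OC(C)(C)Oc2c(C(=O)OC(C)(C)C)c1C | intermediate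
13 | tert-butyl 7-[2-formyl-6-(methoxycarbonyl)-3-(methoxymethoxy)-5-methylphenoxy]-2,2,5,6-tetramethyl-1,3-benzodioxole-4-carboxylate | COCOc1cc(C)c(C(=O)OC)c(Oc2c(C)c(C)c(C(=O)OC(C)(C)C)c3OC(C)(C)Oc23)c1C=O | intermediate
14 | 4-[2-formyl-3-hydroxy-6-(methoxycarbonyl)-5-methylphenoxy]-2,3-dihydroxy-5,6-dimethylbenzoic acid | COC(=O)c1c(C)cc(O)c(C=O)c1Oc1c(C)c(C)c(C(=O)O)c(O)c1O | intermediate
15 | acetic 2,3-diacetoxy-4-[3-acetoxy-2-formyl-6-(methoxycarbonyl)-5-methylphenoxy]-5,6-dimethylbenzoic anhydride | COC(=O)c1c(C)cc(OC(C)=O)c(C=O)c1Oc1c(C)c(C)c(C(=O)OC(C)=O)c(OC(C)=O)c1OC(C)=O | intermediate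
16 | 2,3-diacetoxy-4-[3-acetoxy-2-formyl-6-(methoxycarbonyl)-5-methylphenoxy]-5,6-dimethylbenzoic acid | COC(=O)c1c(C)cc(OC(C)=O)c(C=O)c1Oc1c(C)c(C)c(C(=O)O)c(OC(C)=O)c1OC(C)=O | intermediate
17 | methyl 4-acetoxy-2-[(6,7-diacetoxy-4-methyl-1-oxo-1,3-dihydroisobenzofuran-5-yl)oxy]-3-formyl-6-methylbenzoate | COC(=O)c1c(C)cc(OC(C)=O)c(C=O)c1Oc1c(C)c2COC(=O)c2c(OC(C)=O)c1OC(C)=O | intermediate
18 | methyl 2-[(6,7-dihydroxy-4-methyl-1-oxo-1,3-dihydroisobenzofuran-5-yl)oxy]-3-formyl-4-hydroxy-6-methylbenzoate | COC(=O)c1c(C)cc(O)c(C=O)c1Oc1c(C)c2COC(=O)c2c(O)c1O | intermediate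
19 | methyl 2-[(6,7-dihydroxy-4-methyl-1-oxo-1,3-dihydroisobenzofuran-5-yl)oxy]-4-hydroxy-3-(hydroxymethyl)-6-methylbenzoate (Compound NP-007516) | COC(=O)c1c(C)cc(O)c(CO)c1Oc1c(C)c2c(c(O)c1O)C(=O)OC2 | target

**Step count**

Total steps: 13. Longest linear sequence: 9 steps (steps 1–4 or steps 5–8, then steps 9–13).

**Steps most likely to fail**

Step 12. The aroyloxy radical may lose CO2 before it abstracts the primary benzylic hydrogen, or electron transfer may take place from the aryl ether rings instead of the carboxylate and lead to unselective oxidation. The fallback oxidises the lactone carbon before the ether is made, by lateral metalation instead of anodic oxidation. It sets out from 11 and comes back to the route at 18. LiN(i-Pr)2 in THF at −78 °C should remove a proton from the only methyl group ortho to the ester of 11 and give the benzylic lithium compound tert-butyl 7-bromo-5-(lithiomethyl)-2,2,6-trimethyl-1,3-benzodioxole-4-carboxylate F1 as a solution that is used at once. Treatment of F1 with MoO5·pyridine·HMPA should hydroxylate the carbanion to tert-butyl 7-bromo-5-(hydroxymethyl)-2,2,6-trimethyl-1,3-benzodioxole-4-carboxylate F2 after aqueous work-up. Warming F2 with pyridinium p-toluenesulfonate in toluene should close the hydroxymethyl group on the tert-butyl ester, with loss of tert-butanol, to the phthalide 5-bromo-6,7-(isopropylidenedioxy)-4-methylisobenzofuran-1(3H)-one F3 in the same way as a hydroxy ester lactonises. Hydroxylation of F3 under the conditions of step 8, the lactone reclosing on acidification, should give the phenol 5-hydroxy-6,7-(isopropylidenedioxy)-4-methylisobenzofuran-1(3H)-one F4 as the nucleophile for the ether formation. The caesium phenoxide of F4 should then displace the fluoride of 6 under the conditions of step 9 to give the diaryl ether methyl 3-formyl-2-{[6,7-(isopropylidenedioxy)-4-methyl-1-oxo-1,3-dihydroisobenzofuran-5-yl]oxy}-4-(methoxymethoxy)-6-methylbenzoate F5 with ring C already in place. TFA/H2O should remove the MOM and isopropylidene groups of F5 to give 18, which is reduced with NaBH4 as in the second half of step 13.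

Step 9. The addition of the weakly nucleophilic phenoxide, which is para to an ester and has two ortho substituents, to the crowded fluoroarene may be too slow, so that hydrolysis of the fluoride by traces of hydroxide takes over. The fallback forms the ether with a more nucleophilic phenoxide and introduces the carboxyl group afterwards. It sets out from 9 and comes back to the route at 14. The aryllithium 10, made from 9 as in step 7, is quenched with trimethyl borate to give dimethyl (7-bromo-2,2,5,6-tetramethyl-1,3-benzodioxol-4-yl)boronate F6 in solution. Alkaline hydrogen peroxide should oxidise F6 in the same flask to the phenol 7-bromo-2,2,5,6-tetramethyl-1,3-benzodioxol-4-ol F7 by the usual boron-to-oxygen migration. The phenoxide of F7, para to bromine instead of an ester, should displace the fluoride of 6 (Cs2CO3, DMSO) to give the bromo diaryl ether methyl 2-[(7-bromo-2,2,5,6-tetramethyl-1,3-benzodioxol-4-yl)oxy]-3-formyl-4-(methoxymethoxy)-6-methylbenzoate F8 more readily than 12 does. Palladium-catalysed hydroxycarbonylation of the aryl bromide of F8 (Pd(OAc)2, Xantphos, CO, Et3N, dioxane/H2O) should give the acid 7-[2-formyl-6-(methoxycarbonyl)-3-(methoxymethoxy)-5-methylphenoxy]-2,2,5,6-tetramethyl-1,3-benzodioxole-4-carboxylic acid F9 with the hindered methyl ester untouched. TFA/H2O should then convert F9 into 14 by loss of the MOM and isopropylidene groups.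

Step 4. Methanol may displace the activated fluoride under the basic carbonylation conditions, or oxidative addition at the C–Br bond with two ortho substituents may be slow. The fallback replaces the palladium carbonylation by an organolithium acylation with the aldehyde protected in the flask. It sets out from 5 and comes back to the route at 6. Lithium N,N,N'-trimethylethylenediamide should add to the aldehyde of 5 at −78 °C in THF to give the α-amino alkoxide lithium [3-bromo-2-fluoro-6-(methoxymethoxy)-4-methylphenyl]{[2-(dimethylamino)ethyl](methyl)amino}methanolate F10 as a masked aldehyde. n-BuLi should then exchange the bromine of F10 at −78 °C to give the aryllithium lithium {[2-(dimethylamino)ethyl](methyl)amino}[2-fluoro-3-lithio-6-(methoxymethoxy)-4-methylphenyl]methanolate F11 in the same flask. Methyl chloroformate should acylate the aryllithium carbon of F11 under inverse addition, and aqueous acid work-up releases the aldehyde to give 6.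

**Further compounds**

F1 | step 12 | tert-butyl 7-bromo-5-(lithiomethyl)-2,2,6-trimethyl-1,3-benzodioxole-4-carboxylate | [Li]Cc1c(C)c(Br)c2OC(C)(C)Oc2c1C(=O)OC(C)(C)C
F2 | step 12 | tert-butyl 7-bromo-5-(hydroxymethyl)-2,2,6-trimethyl-1,3-benzodioxole-4-carboxylate | OCc1c(C)c(Br)c2OC(C)(C)Oc2c1C(=O)OC(C)(C)C
F3 | step 12 | 5-bromo-6,7-(isopropylidenedioxy)-4-methylisobenzofuran-1(3H)-one | Cc1c(Br)c2OC(C)(C)Oc2c2C(=O)OCc12
F4 | step 12 | 5-hydroxy-6,7-(isopropylidenedioxy)-4-methylisobenzofuran-1(3H)-one | Cc1c(O)c2OC(C)(C)Oc2c2C(=O)OCc12
F5 | step 12 | methyl 3-formyl-2-{[6,7-(isopropylidenedioxy)-4-methyl-1-oxo-1,3-dihydroisobenzofuran-5-yl]oxy}-4-(methoxymethoxy)-6-methylbenzoate | COCOc1cc(C)c(C(=O)OC)c(Oc2c(C)c3COC(=O)c3c3OC(C)(C)Oc23)c1C=O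
F6 | step 9 | dimethyl (7-bromo-2,2,5,6-tetramethyl-1,3-benzodioxol-4-yl)boronate | COB(OC)c1c(C)c(C)c(Br)c2OC(C)(C)Oc12
F7 | step 9 | 7-bromo-2,2,5,6-tetramethyl-1,3-benzodioxol-4-ol | Cc1c(O)c2OC(C)(C)Oc2c(Br)c1C
F8 | step 9 | methyl 2-[(7-bromo-2,2,5,6-tetramethyl-1,3-benzodioxol-4-yl)oxy]-3-formyl-4-(methoxymethoxy)-6-methylbenzoate | COCOc1cc(C)c(C(=O)OC)c(Oc2c(C)c(C)c(Br)c3OC(C)(C)Oc23)c1C=O
F9 | step 9 | 7-[2-formyl-6-(methoxycarbonyl)-3-(methoxymethoxy)-5-methylphenoxy]-2,2,5,6-tetramethyl-1,3-benzodioxole-4-carboxylic acid | COCOc1cc(C)c(C(=O)OC)c(Oc2c(C)c(C)c(C(=O)O)c3OC(C)(C)Oc23)c1C=O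
F10 | step 4 | lithium [3-bromo-2-fluoro-6-(methoxymethoxy)-4-methylphenyl]{[2-(dimethylamino)ethyl](methyl)amino}methanolate | COCOc1cc(C)c(Br)c(F)c1C(O[Li])N(C)CCN(C)C
F11 | step 4 | lithium {[2-(dimethylamino)ethyl](methyl)amino}[2-fluoro-3-lithio-6-(methoxymethoxy)-4-methylphenyl]methanolate | COCOc1cc(C)c([Li])c(F)c1C(O[Li])N(C)CCN(C)C
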